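**Retrosynthetic overview**
1. Target 11 ⇐ 10 by removal of both allyl groups; 10 ⇐ ketol 9 by β-face hydride reduction of the C12 ketone.
2. Key C–C disconnection C12–C13: ketol 9 ⇐ keto aldehyde 7 by a carbene-catalysed crossed benzoin, with C12 as acyl anion adding to the C13 enone carbonyl. This closes ring C, rebuilds the bicyclo[3.2.1]octane and installs both the C12 and C13 oxygens.
3. 7 ⇐ iodide 6 ⇐ protected GA1 4 by alkoxy-radical β-scission of the C12–C13 bond (the 13-OH becomes the C13 ketone).
4. 4 ⇐ GA1 2 ⇐ gibberellic acid 1 (ring A hydrogenation, allyl ester, allyl carbonate).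
5. Ring order: rings A, B, D and the lactone come intact from 1; ring C is opened and is the only ring formed, last.

Assumption: gibberellic acid (GA3), a low-cost bulk fermentation product, is taken as an admissible commercial starting material. It supplies the skeleton and C3, C4, C5, C6, C8, C9, C10; the route makes the C12–C13 bond and sets C12 and C13.

Numbering (gibberellin convention): ring A = C1–C5, C10; ring B = C5, C6, C8, C9, C10; ring C = C8, C9, C11, C12, C13, C14; ring D = C8, C14, C13, C16, C15. C7 = carboxyl, C17 = exocyclic CH2, C18 = methyl, C19 = lactone carbonyl. GA1 is 1,2-dihydrogibberellic acid. "Protected" means 7-allyl ester plus 3-O-allyloxycarbonyl. The target is 12α-hydroxy-GA1: the 12-OH is axial on ring C, cis to the 13-OH, anti to C16 and syn to C10.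

**Step 1**
Reactants: 1 gibberellic acid (GA3)
Product: 2 GA1 (1,2-dihydrogibberellic acid)
Conditions: H2 (1 atm, stopped at 1.0 equiv uptake), 5% Pd/BaCO3, THF–pyridine 9:1, 20 °C; chromatography
Reagents that add atoms: none
Why: Partial heterogeneous hydrogenation, the long-known way from GA3 to GA1: on the base-poisoned catalyst the cis-disubstituted ring A alkene is saturated ahead of the 1,1-disubstituted C16 methylene, pyridine suppresses hydrogenolysis of the allylic lactone, no stereocentre is created, and the expected modest yield (roughly a third) is acceptable on a cheap starting material.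

**Step 2**
Reactants: 2 GA1 (1,2-dihydrogibberellic acid)
Product: 3 GA1 7-allyl ester
Conditions: allyl bromide (1.5 equiv), KHCO3 (2 equiv), DMF, 20 °C
Reagents that add atoms: allyl bromide, C=CCBr
Why: Carboxylate O-alkylation (SN2) with only bicarbonate as base, so both hydroxyls stay free and the C3 carbinol, which is aldol-related to the lactone carbonyl, is not epimerised.

**Step 3**
Reactants: 3 GA1 7-allyl ester
Product: 4 protected GA1 (13-OH free)
Conditions: allyl chloroformate (3 equiv), pyridine, 4-(dimethylamino)pyridine (10 mol%), CH2Cl2, 0 → 20 °C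
Reagents that add atoms: allyl chloroformate, C=CCOC(=O)Cl
Why: Chloroformate acylation (carbonate formation) is selective for the secondary 3β-OH because the tertiary bridgehead 13-OH is not acylated under these mild conditions; both protecting groups are now allyl-based and fall together at the end.

**Step 4**
Reactants: 4 protected GA1
Product: 6 protected 12-iodo-12,13-seco-13-oxo-GA1, via 13-O-hypoiodite 5 (not isolated)
Conditions: PhI(OAc)2 (1.5 equiv), I2 (1.0 equiv), cyclohexane–CH2Cl2, hν (tungsten lamp), 20 °C
Reagents that add atoms: iodine, [I][I]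
Why: Suárez hypoiodite reaction (alkoxy-radical β-fragmentation): photolysis of the O–I bond of 5 gives the C13 alkoxy radical, which cleaves C12–C13 because that σ bond is nearly perpendicular to the plane of the C16=C17 alkene and leads straight to the conjugated enone (C13–C14 lies close to that plane, C13–C16 would give a vinyl radical), and the primary C12 radical is captured by I2 far faster than it can add back to the enone; no stereocentre other than C13 is touched.

**Step 5**
Reactants: 6 protected 12-iodo-12,13-seco-13-oxo-GA1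
Product: 7 protected 12,13-seco-13-oxo-GA1-12-al
Conditions: Me3NO (anhydrous, 4 equiv), NaHCO3 (2 equiv), DMSO, 20 °C
Reagents that add atoms: trimethylamine N-oxide, C[N+](C)(C)[O-]
Why: Kornblum-type oxidation in its amine N-oxide variant: SN2 attack of the N-oxide oxygen on the unhindered primary iodide and loss of Me3N from the alkoxyammonium ion give the aldehyde at room temperature with no base stronger than bicarbonate, which the α-methylene ketone, esters and lactone tolerate.

**Step 6**
Reactants: 7 protected 12,13-seco-13-oxo-GA1-12-al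
Product: 9 protected 12-oxo-GA1 (13-hydroxy-12-ketone), via Breslow enaminol 8 (not isolated)
Conditions: 2-(pentafluorophenyl)-6,7-dihydro-5H-pyrrolo[2,1-c][1,2,4]triazol-2-ium tetrafluoroborate (20 mol%), i-Pr2NEt (20 mol%), 4 Å molecular sieves, CH2Cl2 (0.01 M), 25 °C; product taken on at once
Reagents that add atoms: none
Why: Proposed new method: the closest known reaction type is the carbene-catalysed intramolecular crossed aldehyde–ketone benzoin cyclisation, here extended to an enone carbonyl and a bridged ring; the triazolylidene converts the C12 aldehyde into enaminol 8 (an acyl anion equivalent), whose C12 can reach the C13 carbonyl only from the ring D face that carries C9, so 1,2-addition closes the six-membered ring C and fixes C13 in the GA1 configuration with the OH outward, whereas Stetter-type attack on C17 would need a seven-membered ring; the closure is estimated to be mildly exergonic despite loss of enone conjugation, and high dilution with a weak base disfavours intermolecular benzoin, aldol closure and exo-to-endo enone isomerisation.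

**Step 7**
Reactants: 9 protected 12-oxo-GA1
Product: 10 protected 12α-hydroxy-GA1
Conditions: LiBH(s-Bu)3 (2.2 equiv), THF, −78 °C; sat. aq NH4Cl
Reagents that add atoms: none
Why: Bulky-hydride reduction under steric approach control: the α-face of the C12 ketone is shielded by C10 and its lactone oxygen, which sit 1,3-syn-axial to it on ring C, so hydride is delivered from the β-face (the side of the C15–C16 bridge) and gives the axial 12α-alcohol, cis to the 13-OH, under kinetic control at a temperature where esters, carbonate and lactone survive.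

**Step 8**
Reactants: 10 protected 12α-hydroxy-GA1
Product: 11 12α-hydroxy-GA1 (target)
Conditions: Pd(PPh3)4 (5 mol%), morpholine (6 equiv), THF, 20 °C; then aqueous citric acid (pH 3), EtOAc extraction
Reagents that add atoms: none
Why: Tsuji–Trost deallylation: zerovalent palladium ionises both the allyl ester and the allyl carbonate, morpholine traps the π-allyl units and the carbonate loses CO2, all under near-neutral conditions that avoid retro-aldol epimerisation at C3 and acid-induced rearrangement of the 13-hydroxy-16-ene unit, while the free tertiary allylic alcohol is not ionised.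

**Compound list**
1 | gibberellic acid (GA3; natural enantiomer; 3β,13-dihydroxy-1,16-diene, 7-acid, 19,10-lactone) | C=C1C[C@]23C[C@@]1(O)CC[C@H]2[C@@]12C=C[C@H](O)[C@@](C)(C(=O)O1)[C@H]2[C@@H]3C(=O)O | starting material
2 | GA1 (1,2-dihydrogibberellic acid; 1,2-dihydro-GA3) | C=C1C[C@]23C[C@@]1(O)CC[C@H]2[C@@]12CC[C@H](O)[C@@](C)(C(=O)O1)[C@H]2[C@@H]3C(=O)O | intermediate
3 | GA1 7-allyl ester | C=C1C[C@]23C[C@@]1(O)CC[C@H]2[C@@]12CC[C@H](O)[C@@](C)(C(=O)O1)[C@H]2[C@@H]3C(=O)OCC=C | intermediate
4 | protected GA1 (7-allyl ester, 3-O-allyloxycarbonyl, 13-OH free) | C=C1C[C@]23C[C@@]1(O)CC[C@H]2[C@@]12CC[C@H](OC(=O)OCC=C)[C@@](C)(C(=O)O1)[C@H]2[C@@H]3C(=O)OCC=C | intermediate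
5 | 13-O-hypoiodite of 4 | C=C1C[C@]23C[C@@]1(OI)CC[C@H]2[C@@]12CC[C@H](OC(=O)OCC=C)[C@@](C)(C(=O)O1)[C@H]2[C@@H]3C(=O)OCC=C | intermediate
6 | protected 12-iodo-12,13-seco-13-oxo-GA1 (C9 carries CH2CH2I; ring D is a 2-methylenecyclopentanone spiro-joined at C8; C3–C6, C8–C10 as in GA1) | C=C1C[C@]2(CC1=O)[C@@H](CCI)[C@@]34CC[C@H](OC(=O)OCC=C)[C@@](C)(C(=O)O3)[C@H]4[C@@H]2C(=O)OCC=C | intermediate
7 | protected 12,13-seco-13-oxo-GA1-12-al (C9 carries CH2CHO) | C=C1C[C@]2(CC1=O)[C@@H](CC=O)[C@@]34CC[C@H](OC(=O)OCC=C)[C@@](C)(C(=O)O3)[C@H]4[C@@H]2C(=O)OCC=C | intermediate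
8 | Breslow enaminol of 7 (C12 bears OH and is doubly bonded to the carbene carbon of the 2-pentafluorophenyl-pyrrolotriazolylidene) | C=C1C[C@]2(CC1=O)[C@@H](CC(O)=C5N(c6c(F)c(F)c(F)c(F)c6F)N=C6CCCN56)[C@@]34CC[C@H](OC(=O)OCC=C)[C@@](C)(C(=O)O3)[C@H]4[C@@H]2C(=O)OCC=C | intermediate
9 | protected 12-oxo-GA1 (ring C re-closed; 13-OH as in GA1, C12 ketone) | C=C1C[C@]23C[C@@]1(O)C(=O)C[C@H]2[C@@]12CC[C@H](OC(=O)OCC=C)[C@@](C)(C(=O)O1)[C@H]2[C@@H]3C(=O)OCC=C | intermediate
10 | protected 12α-hydroxy-GA1 (12-OH axial on ring C, cis to 13-OH, anti to C16) | C=C1C[C@]23C[C@@]1(O)[C@@H](O)C[C@H]2[C@@]12CC[C@H](OC(=O)OCC=C)[C@@](C)(C(=O)O1)[C@H]2[C@@H]3C(=O)OCC=C | intermediate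
11 | 12α-hydroxy-GA1 (CNP0260503.1) | C=C1C[C@]23C[C@@]1(O)[C@@H](O)C[C@H]2[C@@]12CC[C@H](O)[C@@](C)(C(=O)O1)[C@H]2[C@@H]3C(=O)O | target

**Totals**
Total step count: 8. Longest linear sequence: 8 steps (1 → 11).

**Steps most likely to fail, with fallbacks**

Step 4 (hypoiodite fragmentation). Acetyl hypoiodite may attack the 16-ene (iodo-semipinacol shift or iodoacetoxylation) faster than the hypoiodite fragments. The alkoxy radical is then generated without any positive-iodine reagent, setting out from 4. Exchange with tert-butyl nitrite (neat, 20 °C, volatiles removed) gives the 13-O-nitrite ester F1. Photolysis of F1 (365 nm, benzene, 20 °C) in the presence of I2 (1.5 equiv) gives the same C13 alkoxy radical, and β-scission followed by iodine-atom transfer returns the material at iodide 6.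

Step 6 (carbene-catalysed closure of C12–C13; the riskiest step). Possible failures are Stetter-type attack on C17, base-induced aldol closure, or a benzoin equilibrium that lies on the open side. In that case the bond is made reductively and irreversibly, setting out from 7. Conjugate addition of PhSH (cat. Et3N, CH2Cl2, 0 °C) masks the enone as the β-phenylthio ketone F2 (C16 epimers, inconsequential). SmI2 (2.5 equiv, THF, t-BuOH, −78 °C) then effects an intramolecular aldehyde–ketone pinacol coupling through the samarium-chelated ketyl, expected to give the cis-12α,13-diol sulfide F3. Oxidation with mCPBA (1.0 equiv, CH2Cl2, −78 °C) gives the sulfoxide F4. Thermal syn-elimination of F4 (toluene, CaCO3, 110 °C; H16 is the only β-hydrogen) restores the 16-methylene and returns the material at 10, so step 7 is bypassed.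

Step 7 (face selectivity at C12). The C16 bridge carbon next to the ketone may block the β-face more than expected, so that hydride enters from the α-face. The equatorial 12β-alcohol F5 is then made on purpose from 9 (NaBH4, MeOH, −40 °C), and the same α-face accessibility is used for an SN2 inversion. Mitsunobu reaction of F5 (ClCH2CO2H, PPh3, DIAD, toluene, 0 → 20 °C; only the secondary 12-OH reacts) gives the 12α-chloroacetate F6. Thiourea (NaHCO3, EtOH–THF, 40 °C) removes the chloroacetyl group under neutral conditions, and the route is rejoined at 10.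

Step 1 is low-yielding but precedented and is run on the cheapest material.

**Further compounds**
F1 | step 4 | 13-O-nitrite ester of 4 | C=C1C[C@]23C[C@@]1(ON=O)CC[C@H]2[C@@]12CC[C@H](OC(=O)OCC=C)[C@@](C)(C(=O)O1)[C@H]2[C@@H]3C(=O)OCC=C
F2 | step 6 | phenylthio adduct of 7 (C17 bears SPh, C16 sp3, both epimers) | c1ccccc1SCC1C[C@]2(CC1=O)[C@@H](CC=O)[C@@]34CC[C@H](OC(=O)OCC=C)[C@@](C)(C(=O)O3)[C@H]4[C@@H]2C(=O)OCC=C
F3 | step 6 | protected 17-phenylthio-16,17-dihydro-12α-hydroxy-GA1 (cis-12α,13-diol) | c1ccccc1SCC1C[C@]23C[C@@]1(O)[C@@H](O)C[C@H]2[C@@]12CC[C@H](OC(=O)OCC=C)[C@@](C)(C(=O)O1)[C@H]2[C@@H]3C(=O)OCC=C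
F4 | step 6 | sulfoxide of F3 | O=S(c1ccccc1)CC1C[C@]23C[C@@]1(O)[C@@H](O)C[C@H]2[C@@]12CC[C@H](OC(=O)OCC=C)[C@@](C)(C(=O)O1)[C@H]2[C@@H]3C(=O)OCC=C
F5 | step 7 | protected 12β-hydroxy-GA1 (12-OH equatorial, C12 epimer of 10) | C=C1C[C@]23C[C@@]1(O)[C@H](O)C[C@H]2[C@@]12CC[C@H](OC(=O)OCC=C)[C@@](C)(C(=O)O1)[C@H]2[C@@H]3C(=O)OCC=C
F6 | step 7 | 12α-O-chloroacetate of 10 | C=C1C[C@]23C[C@@]1(O)[C@@H](OC(=O)CCl)C[C@H]2[C@@]12CC[C@H](OC(=O)OCC=C)[C@@](C)(C(=O)O1)[C@H]2[C@@H]3C(=O)OCC=C
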